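**Strategy**

The route rests on disconnecting the C2–H and C3–H bonds (4-aryl-4-oxobutanoate numbering: C1 carboxyl, C4 ketone; ring atoms primed). The target is traced to its (E)-2,3-dehydro ester, made by Wittig union of an arylglyoxal with a homogeranyl-substituted phosphorane. An ene-reductase then saturates only the C2=C3 alkene, the one alkene conjugated to both the C4 aryl ketone and the C1 ester, and sets (S)-C2 in the same operation; the two isolated trisubstituted alkenes of the homogeranyl chain cannot accept hydride. The precursor is the methyl ester with both phenols of the hydroquinone ring capped as acetates, so that O2' cannot close a chromanone ring onto C2.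

Key step: step 7

Remark: C2 of the target is S (CO2H > CH2C(=O)Ar > chain CH2 > H), which corresponds to hydride addition to the Re face of C2 of the E alkene (ester and aroyl group trans); it is assumed that geranyl bromide is bought as the pure E isomer (otherwise from geraniol with PBr3) and that the ene-reductases are used as isolated enzymes free of esterase and ketoreductase activity.

**Route**

Step 1
Reactants: 1 2,5-dihydroxyacetophenone
Product: 2 2-acetyl-1,4-phenylene diacetate (2,5-diacetoxyacetophenone)
Conditions: Ac2O (3 equiv), pyridine, DMAP (cat.), CH2Cl2, 0 °C to rt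
Reagents that add atoms: acetic anhydride, CC(=O)OC(C)=O
Why: DMAP-catalysed O-acylation (nucleophilic acyl substitution) should cap both phenols, including the hydrogen-bonded 2-OH, as acetates that shield the hydroquinone from oxidants, silence O2' as a nucleophile and come off in the last step.

Step 2
Reactants: 2 2-acetyl-1,4-phenylene diacetate
Product: 4 2-(2-oxoacetyl)-1,4-phenylene diacetate (2,5-diacetoxyphenylglyoxal), via glyoxal hydrate 3 (not isolated)
Conditions: SeO2 (1.3 equiv), 1,4-dioxane/H2O (30:1), 95 °C; filtration; toluene azeotrope
Reagents that add atoms: selenium dioxide, O=[Se]=O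
Why: Riley oxidation, in which the enol of the aryl methyl ketone attacks SeO2 and the selenium ester collapses to the 1,2-dicarbonyl compound, should give the glyoxal (hydrated in the wet medium, then dried to the free aldehyde) while the weakly acidic medium leaves the aryl acetates in place.

Step 3
Reactants: 5 geranyl bromide [(2E)-1-bromo-3,7-dimethylocta-2,6-diene]; 6 thioanisole (methyl phenyl sulfide)
Product: 8 [(3E)-4,8-dimethylnona-3,7-dien-1-yl](phenyl)sulfane (homogeranyl phenyl sulfide), via (phenylthio)methyllithium 7 (not isolated)
Conditions: 6, n-BuLi, DABCO, THF, 0 °C; then 5, −78 °C to rt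
Reagents that add atoms: none
Why: Lithiation of thioanisole gives a sulfur-stabilised primary organolithium that should displace bromide at C1 of the allylic bromide (SN2 alkylation), adding the one carbon that turns geranyl into homogeranyl without touching the E alkene.

Step 4
Reactants: 8 homogeranyl phenyl sulfide
Product: 10 (3E)-1-iodo-4,8-dimethylnona-3,7-diene (homogeranyl iodide), via sulfonium iodide 9 (not isolated)
Conditions: MeI (10 equiv), NaI (3 equiv), DMF, 75 °C, sealed vessel, dark
Reagents that add atoms: iodomethane, CI; sodium iodide, [Na+].[I-]
Why: Reversible S-methylation turns the phenylthio group into a neutral leaving group, and iodide should then displace thioanisole at the unhindered primary carbon (sulfonium-mediated sulfide-to-iodide exchange, SN2), attack at the S-methyl group merely returning the reagents.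

Step 5
Reactants: 10 homogeranyl iodide; 11 methyl (triphenylphosphoranylidene)acetate
Product: 13 methyl (5E)-6,10-dimethyl-2-(triphenyl-λ5-phosphanylidene)undeca-5,9-dienoate, via phosphonium iodide 12 (not isolated)
Conditions: 11 (2.1 equiv), MeCN, 80 °C; concentration, toluene, filtration of the phosphonium salt
Reagents that add atoms: none
Why: The ester-stabilised ylide is a soft carbon nucleophile that should displace iodide from the primary homoallylic carbon (SN2 C-alkylation of a phosphorus ylide), after which the second equivalent of 11 deprotonates the new phosphonium salt (transylidation) to give the disubstituted ylide.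

Step 6
Reactants: 4 2,5-diacetoxyphenylglyoxal; 13 methyl (5E)-6,10-dimethyl-2-(triphenyl-λ5-phosphanylidene)undeca-5,9-dienoate
Product: 14 methyl (2E,5E)-2-[2-(2,5-diacetoxyphenyl)-2-oxoethylidene]-6,10-dimethylundeca-5,9-dienoate
Conditions: CH2Cl2, 0 °C to rt, dark
Reagents that add atoms: none
Why: Wittig reaction of an α-substituted, ester-stabilised ylide, which should attack only the aldehyde carbon of the 1,2-dicarbonyl compound and, through the product-like transition state typical of such ylides, place the C4 aroyl group trans to the C1 ester (E), the geometry on which the next step depends.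

Step 7
Reactants: 14 methyl (2E,5E)-2-[2-(2,5-diacetoxyphenyl)-2-oxoethylidene]-6,10-dimethylundeca-5,9-dienoate
Product: 15 methyl (2S,5E)-2-[2-(2,5-diacetoxyphenyl)-2-oxoethyl]-6,10-dimethylundeca-5,9-dienoate
Conditions: ene-reductase (Old Yellow Enzyme family, picked from a stereocomplementary panel such as OYE1, OYE2, OYE3, YqjM, OPR1, OPR3, NCR, XenA), NADP+ (cat.), glucose dehydrogenase, D-glucose (3 equiv), KH2PO4/K2HPO4 buffer pH 6.5, DMSO (10% v/v), 30 °C, argon, dark
Reagents that add atoms: none
Why: The C4 ketone oxygen should be held by the His/His (or His/Asn) pair of the active site so that C2, the carbon β to that ketone, lies over N5 of the reduced flavin mononucleotide; hydride passes from N5 to C2, the enolate is protonated at C3 by the conserved tyrosine from the other face (net anti addition of H2), and NADPH, regenerated from D-glucose by glucose dehydrogenase, reloads the flavin. The closest known reaction type is the ene-reductase reduction of 2-substituted 4-oxo-2-enoates to non-racemic γ-keto esters, applied here to a larger and more lipophilic member of that class, hence the enzyme panel and the cosolvent. No skeletal bond is formed and no ring is closed. The one new stereocentre, C2, is set under enzyme control: the binding orientation of the E alkene fixes which face of C2 meets the flavin, and the enzyme retained is the one that delivers hydride to the Re face of C2 (C1, C3 and the chain CH2 clockwise), which gives S. Chemoselectivity is needed and is secured by the substrate, since only the C2=C3 alkene is conjugated to a bound carbonyl, while the trisubstituted chain alkenes, the aryl ketone and the esters are not reduced by the flavin hydride. Facial selectivity also needs a geometrically pure E alkene, which the O2' acetate (no reversible chromanone closure), the thiol-free, slightly acidic buffer and the exclusion of light should preserve.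

Step 8
Reactants: 15 methyl (2S,5E)-2-[2-(2,5-diacetoxyphenyl)-2-oxoethyl]-6,10-dimethylundeca-5,9-dienoate
Product: 16 (2S,5E)-2-[2-(2,5-dihydroxyphenyl)-2-oxoethyl]-6,10-dimethylundeca-5,9-dienoic acid
Conditions: LiOH (6 equiv), degassed THF/MeOH/H2O, 0 °C to rt, argon; then 1 M HCl to pH 3, Na2S2O4 wash
Reagents that add atoms: lithium hydroxide (aqueous), [Li+].[OH-]
Why: Saponification (acyl–oxygen ester hydrolysis) should strip the two aryl acetates first and then the methyl ester, C2 keeping its configuration because attack at C1 is far faster than removal of the C2 hydrogen of an ester or carboxylate, while exclusion of oxygen and the dithionite wash keep the hydroquinone ring from going to the quinone.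

**Compound list**

1 | 2,5-dihydroxyacetophenone | CC(=O)c1cc(O)ccc1O | starting material
2 | 2-acetyl-1,4-phenylene diacetate | CC(=O)c1cc(OC(C)=O)ccc1OC(C)=O | intermediate
3 | 2-(2,2-dihydroxyacetyl)-1,4-phenylene diacetate (glyoxal hydrate, not isolated) | OC(O)C(=O)c1cc(OC(C)=O)ccc1OC(C)=O | intermediate
4 | 2-(2-oxoacetyl)-1,4-phenylene diacetate | O=CC(=O)c1cc(OC(C)=O)ccc1OC(C)=O | intermediate
5 | geranyl bromide, (2E)-1-bromo-3,7-dimethylocta-2,6-diene | CC(C)=CCC/C(C)=C/CBr | starting material
6 | thioanisole | CSc1ccccc1 | starting material
7 | (phenylthio)methyllithium (not isolated) | [Li]CSc1ccccc1 | intermediate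
8 | [(3E)-4,8-dimethylnona-3,7-dien-1-yl](phenyl)sulfane | CC(C)=CCC/C(C)=C/CCSc1ccccc1 | intermediate
9 | [(3E)-4,8-dimethylnona-3,7-dien-1-yl](methyl)(phenyl)sulfonium iodide (racemic at sulfur, not isolated) | CC(C)=CCC/C(C)=C/CC[S+](C)c1ccccc1.[I-] | intermediate
10 | (3E)-1-iodo-4,8-dimethylnona-3,7-diene | CC(C)=CCC/C(C)=C/CCI | intermediate
11 | methyl (triphenylphosphoranylidene)acetate | COC(=O)C=P(c1ccccc1)(c1ccccc1)c1ccccc1 | starting material
12 | [(5E)-1-methoxy-6,10-dimethyl-1-oxoundeca-5,9-dien-2-yl]triphenylphosphonium iodide (racemic, not isolated) | CC(C)=CCC/C(C)=C/CCC(C(=O)OC)[P+](c1ccccc1)(c1ccccc1)c1ccccc1.[I-] | intermediate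
13 | methyl (5E)-6,10-dimethyl-2-(triphenyl-λ5-phosphanylidene)undeca-5,9-dienoate | CC(C)=CCC/C(C)=C/CCC(C(=O)OC)=P(c1ccccc1)(c1ccccc1)c1ccccc1 | intermediate
14 | methyl (2E,5E)-2-[2-(2,5-diacetoxyphenyl)-2-oxoethylidene]-6,10-dimethylundeca-5,9-dienoate | CC(C)=CCC/C(C)=C/CC/C(=C\C(=O)c1cc(OC(C)=O)ccc1OC(C)=O)C(=O)OC | intermediate
15 | methyl (2S,5E)-2-[2-(2,5-diacetoxyphenyl)-2-oxoethyl]-6,10-dimethylundeca-5,9-dienoate | CC(C)=CCC/C(C)=C/CC[C@@H](CC(=O)c1cc(OC(C)=O)ccc1OC(C)=O)C(=O)OC | intermediate
16 | (2S,5E)-2-[2-(2,5-dihydroxyphenyl)-2-oxoethyl]-6,10-dimethylundeca-5,9-dienoic acid | CC(C)=CCC/C(C)=C/CC[C@@H](CC(=O)c1cc(O)ccc1O)C(=O)O | target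

**Totals**

Total step count: 8. Longest linear sequence: 6 steps (steps 3, 4, 5, 6, 7, 8).

**Steps most likely to fail**

1. Step 7. The large, lipophilic substrate may be taken up slowly or bind in two orientations, so that turnover stalls or hydride reaches both faces of C2. Fallback: setting out from 14, the doubly activated alkene is reduced without stereocontrol by dissolving-metal conjugate reduction (Zn dust, AcOH/THF, 0 °C to rt) to racemic methyl (5E)-2-[2-(2,5-diacetoxyphenyl)-2-oxoethyl]-6,10-dimethylundeca-5,9-dienoate F1. The enantiomers are then separated by preparative supercritical-fluid chromatography on an amylose tris(3,5-dimethylphenylcarbamate) phase; the S enantiomer is 15, where the route is rejoined.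

2. Step 5. Substitution at the unactivated primary carbon may be slow, so that E2 loss of HI to the conjugated diene and incomplete transylidation compete. Fallback: setting out from 10, the sodium salt of trimethyl phosphonoacetate (NaH, DMSO, rt to 50 °C) is C-alkylated to methyl (5E)-2-(dimethoxyphosphoryl)-6,10-dimethylundeca-5,9-dienoate F2. Its sodium salt (NaH, THF, 0 °C) is combined with glyoxal 4 at −78 °C in a Horner–Wadsworth–Emmons reaction, and chromatographic removal of any Z isomer should leave 14, where the route is rejoined.

3. Step 2. The hot aqueous H2SeO3 medium may hydrolyse an aryl acetate, or the aldehyde may be oxidised further to the arylglyoxylic acid. Fallback: setting out from 2, α-bromination (CuBr2, EtOAc/CHCl3, reflux) gives 2-(2-bromoacetyl)-1,4-phenylene diacetate F3. Kornblum oxidation (DMSO, NaHCO3, rt) then converts the bromomethyl ketone into the glyoxal, obtained as hydrate 3 on aqueous work-up and dried as in step 2 to come back at 4.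

**Further compounds**

F1 | step 7 | racemic methyl (5E)-2-[2-(2,5-diacetoxyphenyl)-2-oxoethyl]-6,10-dimethylundeca-5,9-dienoate | CC(C)=CCC/C(C)=C/CCC(CC(=O)c1cc(OC(C)=O)ccc1OC(C)=O)C(=O)OC
F2 | step 5 | methyl (5E)-2-(dimethoxyphosphoryl)-6,10-dimethylundeca-5,9-dienoate (racemic) | CC(C)=CCC/C(C)=C/CCC(C(=O)OC)P(=O)(OC)OC
F3 | step 2 | 2-(2-bromoacetyl)-1,4-phenylene diacetate | BrCC(=O)c1cc(OC(C)=O)ccc1OC(C)=O
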